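- Take the charges of green and change one thing, the order of addition: grey feeds Yx, amber and ochre bring Jy late.

| flask | Jy | Yx | remark | time |
|---|---|---|---|---|
| zeta | 0.32 M | 0.95 equiv | run made earlier |  |
| delta | 0.32 M | 0.47 equiv | run made earlier |  |
| epsilon | 0.32 M | 1.9 equiv | run made earlier |  |
| theta | 0.48 M | 0.95 equiv | run made earlier |  |
| grey | 0.32 M | 0.950 equiv (fed, over 6.0 d) | all else is in the flask from the start; the feed brings no volume worth counting | 10 d |
| amber | 0.32 M (in portions, 5, over 6.0 d) | 0.950 equiv | first portion at the start, last at 6.0 d | 10 d |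
| green | 0.32 M | 0.950 equiv | everything together at the start | 10 d |
| ochre | 0.32 M (fed, over 6.0 d) | 0.950 equiv | all else is in the flask from the start; the feed brings no volume worth counting | 10 d |

- zeta (time / d: Ze / %, Dw / %): 0.500: 38.7, 8.8; 0.833: 54.4, 5.0; 1.04: 63.0, 4.9; 1.67: 64.2, 1.7; 2.50: 64.8, 0.8; 4.00: 65.2, 1.0; 6.00: 66.0, 0
- delta (time / d: Ze / %, Dw / %): 0.500: 33.9, 4.8; 1.67: 40.1, 0; 3.00: 38.5, 0; 4.00: 36.9, 0; 6.00: 40.1, 0.6; 8.00: 37.5, 0; 10.0: 39.6, 0
- epsilon (time / d: Ze / %, Dw / %): 0.833: 50.8, 16.5; 1.25: 67.3, 9.5; 1.67: 76.6, 3.9; 3.00: 84.5, 0.9; 4.00: 85.4, 0; 6.00: 86.1, 0; 10.0: 86.3, 0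
- theta (time / d: Ze / %, Dw / %): 0.833: 55.1, 9.2; 1.67: 65.5, 0.6; 3.00: 68.0, 0; 5.00: 65.4, 0; 10.0: 67.0, 0

(readings scatter by 1 percentage point)

- the earlier runs were read with a standard deviation of 1 percentage point

1. the flask that comes out highest in amount of Ze, in percent of the Jy charged; "all alike" if 1.5 percentage points covers them all (grey / amber / green / ochre / all alike)
2. amount of Ze at the end, in percent of the Jy charged, grey
3. amount of Ze at the end, in percent of the Jy charged, amber
4. amount of Ze at the end, in percent of the Jy charged, green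
5. amount of Ze at the end, in percent of the Jy charged, ochre

- Zeta looks contradictory: it holds 0.95 equiv of Yx, yet its last reading gives Ze at 66.0% with Dw at 0%, so a third of the Jy reads as neither.
- I clear this with a second path for Yx. Suppose Jy reacts at k times its fraction, while Yx is lost at the same k times its own fraction, besides what Jy takes. Then Yx reaches zero when kt equals the equivalents, and ln(1/(1 − Ze)) per equivalent should read near one.
- The runs read 1.07 for delta, 1.14 for zeta and 1.05 for epsilon.
- The first zeta reading of Ze gives k as 0.979 d⁻¹.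
- For ochre I reckon in fractions of the charge. Jy enters evenly over 6.0 d, and I call s the standing share, the fraction of Jy at which uptake equals feed: 0.170.
- Jy climbs towards s while Yx falls. Put x for the equivalents over s, here 5.58, and T for kt. Yx reaches zero where exp(T) equals one plus T plus x, so ochre's T is 2.17.
- That comes at 2.22 d, earlier than the end of the feed. Ze then holds s times (T minus one plus exp(−T)), which for ochre is 21.8%.
- The forecast names grey as highest, with grey 88%, amber 31%, green 65% and ochre 28%, reasoning that “Slow Jy feed, or portions, leaves Yx alone to destroy itself”. My ochre figure stands below its figure.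
- The flasks give grey as highest: grey 94.3%, amber 26.5%, green 65.6%, ochre 21.7%.

    Jy + Yx ⇌ Dw (K = 1.60 M⁻¹, k = 0.160 M⁻¹ h⁻¹)
    Jy + Yx → Ze, rate k2*[Jy] as long as [Yx] is above zero (k = 0.0480 h⁻¹)
    Yx → Zu (k = 0.0440 h⁻¹)

- At 10.0 d ochre holds Jy at 78.3% and Yx at 0% of its own charge, which makes Yx the limiting reagent, with Ze at 21.7% against my 21.8%. The neighbouring flask is ochre with 0.380 equiv of Yx and the same s, 0.170. Its x is 2.23, its T is 1.57, and the reckoned Ze is 13.3%. At 10.0 d the neighbouring flask holds Jy at 86.7% and Ze at 13.3%.

Readings and results were generated by integration with made-up constants; the scatter is artificial.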